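**Retrosynthetic overview**
1. The oxolane hides a succinic acid: ring C5–C4–C3 plus the exocyclic acetoxymethyl carbon C9 are its four carbons (C5 and C9 the carboxyl carbons), and each α-carbon (C4, C3) carries an aryl carbinol (C7′ outside the ring, C2 inside) in a syn-aldol relationship.
2. Key disconnection: O1–C5 and C2–C3 together, by an Evans syn-aldol/lactonisation of bis-imide 14 with aldehyde 16. The enabling feature is the 1,4-relationship of O1 and C5 across C2–C3–C4 of the oxolane: with C5 as an acyl carbon, the C2 aldolate oxygen closes the five-membered ring on it and expels the first auxiliary.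
3. 14 comes from an Evans syn-aldol of pentenoyl imide 3 with 4-methoxybenzaldehyde (sets C4 and C7′), O-silylation, cleavage of the alkene to the C9 acid and attachment of the enantiomeric auxiliary.
4. After the key step: auxiliary off and C9 to CH2OH; lactone carbonyl C5 to CH2 by reductive acetylation and ionic hydrogenation (both acetates arrive in the same operation); phenol unmasked last.
5. Ring order: the oxolane is the only ring made (step 8, as a γ-lactone); both arenes are bought.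

Key step: step 8

Remark: locants follow the target oxolane (O1, C2 = CH–aryl, C3 = CH–CH2OAc, C4, C5 = OCH2); C7′ is the anisyl carbinol carbon and C9 the acetoxymethyl carbon. Aldehyde 16 is prepared because its commercial supply is not assumed.

Step 1
Reactants: 1 (S)-4-benzyl-1,3-oxazolidin-2-one; 2 pent-4-enoyl chloride
Product: 3 (S)-4-benzyl-3-(pent-4-enoyl)-1,3-oxazolidin-2-one
Conditions: Et3N, DMAP (cat.), CH2Cl2, 0 °C → rt
Reagents that add atoms: none
Why: DMAP-catalysed N-acylation of an oxazolidinone with an acid chloride is routine and touches no stereocentre.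

Step 2
Reactants: 3 (S)-4-benzyl-3-(pent-4-enoyl)-1,3-oxazolidin-2-one; 4 4-methoxybenzaldehyde
Product: 7 (S)-4-benzyl-3-[(2S)-2-[(S)-hydroxy(4-methoxyphenyl)methyl]pent-4-enoyl]-1,3-oxazolidin-2-one, via Z-boron enolate 5 (not isolated), via boron aldolate 6 (not isolated)
Conditions: n-Bu2BOTf, i-Pr2NEt, CH2Cl2, 0 °C; 4, −78 → 0 °C; pH 7 buffer, MeOH, 30% H2O2, 0 °C
Reagents that add atoms: none
Why: Evans syn-aldol reaction: the Z-boron enolate 5 should react through a Zimmerman–Traxler chair on the face away from the benzyl group of the (S)-auxiliary, which sets C4 and C7′ together (S,S, syn), and the alkene stands in for the C9 carboxyl so that the new hydroxyl has nothing to lactonise onto.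

Step 3
Reactants: 7 (S)-4-benzyl-3-[(2S)-2-[(S)-hydroxy(4-methoxyphenyl)methyl]pent-4-enoyl]-1,3-oxazolidin-2-one
Product: 8 (S)-4-benzyl-3-[(2S)-2-[(S)-(4-methoxyphenyl)(triethylsilyloxy)methyl]pent-4-enoyl]-1,3-oxazolidin-2-one
Conditions: TESOTf, 2,6-lutidine, CH2Cl2, −78 → 0 °C
Reagents that add atoms: triethylsilyl triflate, CC[Si](CC)(CC)OS(=O)(=O)C(F)(F)F
Why: silyl triflate/2,6-lutidine silylation of a hindered secondary alcohol is standard, and the TES ether keeps O7′ from closing the wrong lactone once C9 becomes a carboxyl.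

Step 4
Reactants: 8 (S)-4-benzyl-3-[(2S)-2-[(S)-(4-methoxyphenyl)(triethylsilyloxy)methyl]pent-4-enoyl]-1,3-oxazolidin-2-one
Product: 10 (S)-4-benzyl-3-[(2S)-2-[(S)-(4-methoxyphenyl)(triethylsilyloxy)methyl]-4-oxobutanoyl]-1,3-oxazolidin-2-one, via secondary ozonide 9 (not isolated)
Conditions: O3, CH2Cl2, −78 °C (indicator end point); PPh3, −78 °C → rt
Reagents that add atoms: ozone, [O-][O+]=O
Why: ozonolysis with reductive work-up, in which the terminal alkene should react far faster than the anisyl ring when ozone is dosed to an indicator end point at −78 °C.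

Step 5
Reactants: 10 (S)-4-benzyl-3-[(2S)-2-[(S)-(4-methoxyphenyl)(triethylsilyloxy)methyl]-4-oxobutanoyl]-1,3-oxazolidin-2-one
Product: 11 (3S)-4-[(S)-4-benzyl-2-oxo-1,3-oxazolidin-3-yl]-3-[(S)-(4-methoxyphenyl)(triethylsilyloxy)methyl]-4-oxobutanoic acid
Conditions: NaClO2, NaH2PO4, 2-methylbut-2-ene, t-BuOH/H2O, 0 °C → rt
Reagents that add atoms: sodium chlorite, [Na+].[O-]Cl=O
Why: Pinnick oxidation is buffered and mild, so the TES ether, the imide and the C4 stereocentre should survive.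

Step 6
Reactants: 11 (3S)-4-[(S)-4-benzyl-2-oxo-1,3-oxazolidin-3-yl]-3-[(S)-(4-methoxyphenyl)(triethylsilyloxy)methyl]-4-oxobutanoic acid; 12 (R)-4-benzyl-1,3-oxazolidin-2-one
Product: 14 (S)-4-benzyl-3-[(2S)-4-[(R)-4-benzyl-2-oxo-1,3-oxazolidin-3-yl]-2-[(S)-(4-methoxyphenyl)(triethylsilyloxy)methyl]-4-oxobutanoyl]-1,3-oxazolidin-2-one, via mixed pivalic anhydride 13 (not isolated)
Conditions: PivCl, Et3N, THF, −20 °C; 12, LiCl, −20 °C → rt
Reagents that add atoms: none
Why: N-acylation of the oxazolidinone through the mixed pivalic anhydride with LiCl/Et3N needs no strong base, so the unhindered C9 carboxyl should be converted without epimerising C4 or disturbing the first imide.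

Step 7
Reactants: 15 4-hydroxybenzaldehyde
Product: 16 4-(triisopropylsilyloxy)benzaldehyde
Conditions: TIPSCl, imidazole, DMF, rt
Reagents that add atoms: triisopropylsilyl chloride, CC(C)[Si](Cl)(C(C)C)C(C)C
Why: standard silylation of a phenol, TIPS being chosen because an aryl TIPS ether should withstand LiOOH, borane, DIBAL-H, BF3 at −78 °C and buffered HF·pyridine and still fall to fluoride at the end.

Step 8
Reactants: 14 (S)-4-benzyl-3-[(2S)-4-[(R)-4-benzyl-2-oxo-1,3-oxazolidin-3-yl]-2-[(S)-(4-methoxyphenyl)(triethylsilyloxy)methyl]-4-oxobutanoyl]-1,3-oxazolidin-2-one; 16 4-(triisopropylsilyloxy)benzaldehyde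
Product: 20 (R)-4-benzyl-3-[(2R,3R,4S)-4-[(S)-(4-methoxyphenyl)(triethylsilyloxy)methyl]-5-oxo-2-[4-(triisopropylsilyloxy)phenyl]oxolane-3-carbonyl]-1,3-oxazolidin-2-one, via Z-boron enolate 17 (not isolated), via boron aldolate 18 (not isolated), via hydroxy bis-imide 19 (not isolated)
Conditions: n-Bu2BOTf (1.3 equiv), i-Pr2NEt, CH2Cl2, 0 °C; 16, −78 → 0 °C; pH 7 buffer, MeOH, 30% H2O2, 0 °C → rt
Reagents that add atoms: none
Why: Bu2BOTf/i-Pr2NEt should enolise only the unbranched C9 imide to the Z-boron enolate 17, which adds to 16 through a Zimmerman–Traxler chair to give aldolate 18; once the B–O bond is cleaved, the C2 hydroxyl of 19 attacks the C5 N-acyloxazolidinone and expels the (S)-auxiliary, so the C2–C3 and O1–C5 bonds are made in one operation. The closest known reaction type is the Evans syn-aldol/lactonisation of succinic half-ester imides used for paraconic acids, here with an imide instead of an ester as the internal acyl acceptor. The lactone closes by a 5-exo-trig acyl substitution (addition–elimination) at C5. C3 and C2 are set by the (R)-auxiliary (attack on the enolate face opposite its benzyl group, aryl equatorial in the chair, syn aldol = 2,3-trans lactone), while C4 and C7′ are carried unchanged from step 2; the resulting all-trans lactone is also the thermodynamic isomer, so any epimerisation at C3 or C4 would be self-correcting. The step needs site-selective enolisation (the CH2 of the C9 imide is far more accessible than the α-branched C–H of the C5 imide, and the boron reagent is limited), reagent control over the resident C4 stereocentre (Evans boron enolates normally override a β-stereocentre), and O7′ blocked as its TES ether so that only the C2 oxygen can be acylated.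

Step 9
Reactants: 20 (R)-4-benzyl-3-[(2R,3R,4S)-4-[(S)-(4-methoxyphenyl)(triethylsilyloxy)methyl]-5-oxo-2-[4-(triisopropylsilyloxy)phenyl]oxolane-3-carbonyl]-1,3-oxazolidin-2-one
Product: 22 (2R,3R,4S)-4-[(S)-(4-methoxyphenyl)(triethylsilyloxy)methyl]-5-oxo-2-[4-(triisopropylsilyloxy)phenyl]oxolane-3-carboxylic acid, via peroxy acid 21 (not isolated)
Conditions: LiOH·H2O, 30% H2O2, THF/H2O (3:1), 0 °C; aq. Na2SO3; 1 M HCl to pH 3, 0 °C
Reagents that add atoms: hydrogen peroxide (as LiOOH), OO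
Why: hydroperoxide-mediated Evans auxiliary cleavage attacks the exocyclic imide carbonyl selectively, sulfite reduces the peracid 21, and acidification should re-close any lactone that opened, the all-trans arrangement being the stable one.

Step 10
Reactants: 22 (2R,3R,4S)-4-[(S)-(4-methoxyphenyl)(triethylsilyloxy)methyl]-5-oxo-2-[4-(triisopropylsilyloxy)phenyl]oxolane-3-carboxylic acid
Product: 23 (3S,4S,5R)-4-(hydroxymethyl)-3-[(S)-(4-methoxyphenyl)(triethylsilyloxy)methyl]-5-[4-(triisopropylsilyloxy)phenyl]oxolan-2-one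
Conditions: BH3·SMe2, THF, 0 °C → rt; MeOH
Reagents that add atoms: none
Why: borane reduces a carboxylic acid much faster than a γ-lactone (chemoselective acid reduction), and the neutral medium avoids acyl migration of the lactone to the new hydroxyl.

Step 11
Reactants: 23 (3S,4S,5R)-4-(hydroxymethyl)-3-[(S)-(4-methoxyphenyl)(triethylsilyloxy)methyl]-5-[4-(triisopropylsilyloxy)phenyl]oxolan-2-one
Product: 24 (3S,4S,5R)-3-[(S)-hydroxy(4-methoxyphenyl)methyl]-4-(hydroxymethyl)-5-[4-(triisopropylsilyloxy)phenyl]oxolan-2-one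
Conditions: HF·pyridine, pyridine, THF, 0 °C
Reagents that add atoms: none
Why: buffered HF·pyridine should cleave the alkyl TES ether while the phenolic TIPS ether, which is stable to acidic fluoride, stays, and no ionising acid reaches the anisyl carbinol.

Step 12
Reactants: 24 (3S,4S,5R)-3-[(S)-hydroxy(4-methoxyphenyl)methyl]-4-(hydroxymethyl)-5-[4-(triisopropylsilyloxy)phenyl]oxolan-2-one
Product: 26 (3S,4S,5R)-3-[(S)-acetoxy(4-methoxyphenyl)methyl]-4-(acetoxymethyl)-5-[4-(triisopropylsilyloxy)phenyl]oxolan-2-yl acetate (both C2 epimers), via lactol aluminate 25 (not isolated)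
Conditions: DIBAL-H (3.5 equiv), CH2Cl2, −78 °C; pyridine, DMAP, Ac2O, −78 → 0 °C; Rochelle salt work-up
Reagents that add atoms: acetic anhydride, CC(=O)OC(C)=O
Why: reductive acetylation of a lactone: DIBAL-H stops at the aluminium hemiacetal 25 at −78 °C and in situ acylation traps it as the α-acetoxy ether while the two aluminium alkoxides become the two acetates of the target, so the O1–C5 bond made in step 8 is never opened.

Step 13
Reactants: 26 (3S,4S,5R)-3-[(S)-acetoxy(4-methoxyphenyl)methyl]-4-(acetoxymethyl)-5-[4-(triisopropylsilyloxy)phenyl]oxolan-2-yl acetate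
Product: 27 [(2R,3S,4R)-4-[(S)-acetoxy(4-methoxyphenyl)methyl]-2-[4-(triisopropylsilyloxy)phenyl]oxolan-3-yl]methyl acetate
Conditions: Et3SiH, BF3·OEt2, CH2Cl2, −78 °C
Reagents that add atoms: none
Why: ionic hydrogenation of an α-acetoxy ether: BF3 ionises the acetal acetate to the cyclic oxocarbenium ion, which Et3SiH reduces to the C5 methylene, and at −78 °C this ionisation should be far faster than that of the p-methoxybenzylic acetate or of the benzylic C2–O bond; no stereocentre is created.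

Step 14
Reactants: 27 [(2R,3S,4R)-4-[(S)-acetoxy(4-methoxyphenyl)methyl]-2-[4-(triisopropylsilyloxy)phenyl]oxolan-3-yl]methyl acetate
Product: 28 [(2R,3S,4R)-4-[(S)-acetoxy(4-methoxyphenyl)methyl]-2-(4-hydroxyphenyl)oxolan-3-yl]methyl acetate
Conditions: TBAF, AcOH, THF, 0 °C
Reagents that add atoms: none
Why: fluoride cleaves the aryl silyl ether within minutes at 0 °C, and buffering with acetic acid keeps the medium non-basic so that the two acetates should neither cleave nor migrate.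

**Compound list**
1 | (S)-4-benzyl-1,3-oxazolidin-2-one | O=C1N[C@@H](Cc2ccccc2)CO1 | starting material
2 | pent-4-enoyl chloride | C=CCCC(Cl)=O | starting material
3 | (S)-4-benzyl-3-(pent-4-enoyl)-1,3-oxazolidin-2-one | C=CCCC(=O)N1[C@@H](Cc2ccccc2)COC1=O | intermediate
4 | 4-methoxybenzaldehyde | COc1ccc(C=O)cc1 | starting material
5 | (Z)-dibutylboron enolate of 3 | C=CC/C=C(\OB(CCCC)CCCC)N1[C@@H](Cc2ccccc2)COC1=O | intermediate
6 | dibutylboron aldolate of 7 | COc1ccc([C@@H](OB(CCCC)CCCC)[C@H](CC=C)C(=O)N2[C@@H](Cc3ccccc3)COC2=O)cc1 | intermediate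
7 | (S)-4-benzyl-3-[(2S)-2-[(S)-hydroxy(4-methoxyphenyl)methyl]pent-4-enoyl]-1,3-oxazolidin-2-one | COc1ccc([C@@H](O)[C@H](CC=C)C(=O)N2[C@@H](Cc3ccccc3)COC2=O)cc1 | intermediate
8 | (S)-4-benzyl-3-[(2S)-2-[(S)-(4-methoxyphenyl)(triethylsilyloxy)methyl]pent-4-enoyl]-1,3-oxazolidin-2-one | COc1ccc([C@@H](O[Si](CC)(CC)CC)[C@H](CC=C)C(=O)N2[C@@H](Cc3ccccc3)COC2=O)cc1 | intermediate
9 | secondary ozonide (1,2,4-trioxolane) of 8, epimers at the trioxolane carbon | COc1ccc([C@@H](O[Si](CC)(CC)CC)[C@H](CC2OCOO2)C(=O)N2[C@@H](Cc3ccccc3)COC2=O)cc1 | intermediate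
10 | (S)-4-benzyl-3-[(2S)-2-[(S)-(4-methoxyphenyl)(triethylsilyloxy)methyl]-4-oxobutanoyl]-1,3-oxazolidin-2-one | COc1ccc([C@@H](O[Si](CC)(CC)CC)[C@H](CC=O)C(=O)N2[C@@H](Cc3ccccc3)COC2=O)cc1 | intermediate
11 | (3S)-4-[(S)-4-benzyl-2-oxo-1,3-oxazolidin-3-yl]-3-[(S)-(4-methoxyphenyl)(triethylsilyloxy)methyl]-4-oxobutanoic acid | COc1ccc([C@@H](O[Si](CC)(CC)CC)[C@H](CC(=O)O)C(=O)N2[C@@H](Cc3ccccc3)COC2=O)cc1 | intermediate
12 | (R)-4-benzyl-1,3-oxazolidin-2-one | O=C1N[C@H](Cc2ccccc2)CO1 | starting material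
13 | mixed pivalic anhydride of 11 | COc1ccc([C@@H](O[Si](CC)(CC)CC)[C@H](CC(=O)OC(=O)C(C)(C)C)C(=O)N2[C@@H](Cc3ccccc3)COC2=O)cc1 | intermediate
14 | (S)-4-benzyl-3-[(2S)-4-[(R)-4-benzyl-2-oxo-1,3-oxazolidin-3-yl]-2-[(S)-(4-methoxyphenyl)(triethylsilyloxy)methyl]-4-oxobutanoyl]-1,3-oxazolidin-2-one (bis-imide) | COc1ccc([C@@H](O[Si](CC)(CC)CC)[C@H](CC(=O)N2[C@H](Cc3ccccc3)COC2=O)C(=O)N2[C@@H](Cc3ccccc3)COC2=O)cc1 | intermediate
15 | 4-hydroxybenzaldehyde | O=Cc1ccc(O)cc1 | starting material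
16 | 4-(triisopropylsilyloxy)benzaldehyde | O=Cc1ccc(O[Si](C(C)C)(C(C)C)C(C)C)cc1 | intermediate
17 | (Z)-dibutylboron enolate of 14 at the C9 imide | COc1ccc([C@@H](O[Si](CC)(CC)CC)[C@H](/C=C(\OB(CCCC)CCCC)N2[C@H](Cc3ccccc3)COC2=O)C(=O)N2[C@@H](Cc3ccccc3)COC2=O)cc1 | intermediate
18 | open-chain dibutylboron syn-aldolate of 19 | COc1ccc([C@@H](O[Si](CC)(CC)CC)[C@H]([C@H]([C@@H](OB(CCCC)CCCC)c2ccc(O[Si](C(C)C)(C(C)C)C(C)C)cc2)C(=O)N2[C@H](Cc3ccccc3)COC2=O)C(=O)N2[C@@H](Cc3ccccc3)COC2=O)cc1 | intermediate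
19 | (S)-4-benzyl-3-[(2S,3R)-4-[(R)-4-benzyl-2-oxo-1,3-oxazolidin-3-yl]-3-[(R)-hydroxy[4-(triisopropylsilyloxy)phenyl]methyl]-2-[(S)-(4-methoxyphenyl)(triethylsilyloxy)methyl]-4-oxobutanoyl]-1,3-oxazolidin-2-one (hydroxy bis-imide) | COc1ccc([C@@H](O[Si](CC)(CC)CC)[C@H]([C@H]([C@@H](O)c2ccc(O[Si](C(C)C)(C(C)C)C(C)C)cc2)C(=O)N2[C@H](Cc3ccccc3)COC2=O)C(=O)N2[C@@H](Cc3ccccc3)COC2=O)cc1 | intermediate
20 | (R)-4-benzyl-3-[(2R,3R,4S)-4-[(S)-(4-methoxyphenyl)(triethylsilyloxy)methyl]-5-oxo-2-[4-(triisopropylsilyloxy)phenyl]oxolane-3-carbonyl]-1,3-oxazolidin-2-one | COc1ccc([C@@H](O[Si](CC)(CC)CC)[C@H]2C(=O)O[C@@H](c3ccc(O[Si](C(C)C)(C(C)C)C(C)C)cc3)[C@@H]2C(=O)N2[C@H](Cc3ccccc3)COC2=O)cc1 | intermediate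
21 | (2R,3R,4S)-4-[(S)-(4-methoxyphenyl)(triethylsilyloxy)methyl]-5-oxo-2-[4-(triisopropylsilyloxy)phenyl]oxolane-3-carboperoxoic acid | COc1ccc([C@@H](O[Si](CC)(CC)CC)[C@H]2C(=O)O[C@@H](c3ccc(O[Si](C(C)C)(C(C)C)C(C)C)cc3)[C@@H]2C(=O)OO)cc1 | intermediate
22 | (2R,3R,4S)-4-[(S)-(4-methoxyphenyl)(triethylsilyloxy)methyl]-5-oxo-2-[4-(triisopropylsilyloxy)phenyl]oxolane-3-carboxylic acid | COc1ccc([C@@H](O[Si](CC)(CC)CC)[C@H]2C(=O)O[C@@H](c3ccc(O[Si](C(C)C)(C(C)C)C(C)C)cc3)[C@@H]2C(=O)O)cc1 | intermediate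
23 | (3S,4S,5R)-4-(hydroxymethyl)-3-[(S)-(4-methoxyphenyl)(triethylsilyloxy)methyl]-5-[4-(triisopropylsilyloxy)phenyl]oxolan-2-one | COc1ccc([C@@H](O[Si](CC)(CC)CC)[C@H]2C(=O)O[C@@H](c3ccc(O[Si](C(C)C)(C(C)C)C(C)C)cc3)[C@@H]2CO)cc1 | intermediate
24 | (3S,4S,5R)-3-[(S)-hydroxy(4-methoxyphenyl)methyl]-4-(hydroxymethyl)-5-[4-(triisopropylsilyloxy)phenyl]oxolan-2-one | COc1ccc([C@@H](O)[C@H]2C(=O)O[C@@H](c3ccc(O[Si](C(C)C)(C(C)C)C(C)C)cc3)[C@@H]2CO)cc1 | intermediate
25 | tris(diisobutylaluminium) alkoxide of the lactol of 24, both lactol epimers | COc1ccc([C@@H](O[Al](CC(C)C)CC(C)C)[C@H]2C(O[Al](CC(C)C)CC(C)C)O[C@@H](c3ccc(O[Si](C(C)C)(C(C)C)C(C)C)cc3)[C@@H]2CO[Al](CC(C)C)CC(C)C)cc1 | intermediate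
26 | (3S,4S,5R)-3-[(S)-acetoxy(4-methoxyphenyl)methyl]-4-(acetoxymethyl)-5-[4-(triisopropylsilyloxy)phenyl]oxolan-2-yl acetate, both C2 epimers | COc1ccc([C@@H](OC(C)=O)[C@H]2C(OC(C)=O)O[C@@H](c3ccc(O[Si](C(C)C)(C(C)C)C(C)C)cc3)[C@@H]2COC(C)=O)cc1 | intermediate
27 | [(2R,3S,4R)-4-[(S)-acetoxy(4-methoxyphenyl)methyl]-2-[4-(triisopropylsilyloxy)phenyl]oxolan-3-yl]methyl acetate | COc1ccc([C@@H](OC(C)=O)[C@H]2CO[C@@H](c3ccc(O[Si](C(C)C)(C(C)C)C(C)C)cc3)[C@@H]2COC(C)=O)cc1 | intermediate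
28 | [(2R,3S,4R)-4-[(S)-acetoxy(4-methoxyphenyl)methyl]-2-(4-hydroxyphenyl)oxolan-3-yl]methyl acetate | COc1ccc([C@@H](OC(C)=O)[C@H]2CO[C@@H](c3ccc(O)cc3)[C@@H]2COC(C)=O)cc1 | target

**Totals**
Total step count: 14. Longest linear sequence: 13 steps (steps 1–6 and 8–14; step 7 is a one-step branch).

**Steps most likely to fail, with fallbacks**

Step 8. What may go wrong: enolisation losing its site-selectivity (boron binding to the hindered imide), the resident C4 stereocentre working against the auxiliary (mismatched double stereodifferentiation), or the aldolate failing to acylate. Fallback: the same aldol–lactonisation is run on an unsubstituted succinate and the anisyl carbinol is attached afterwards. It sets out from 12 and 16 and comes back at 24. 12 is N-acylated with methyl 4-chloro-4-oxobutanoate (Et3N, DMAP) to (R)-4-benzyl-3-(4-methoxy-4-oxobutanoyl)-1,3-oxazolidin-2-one F1. Bu2BOTf/i-Pr2NEt and 16 should then give, by syn-aldol and loss of methanol, the lactone imide (R)-4-benzyl-3-[(2R,3R)-5-oxo-2-[4-(triisopropylsilyloxy)phenyl]oxolane-3-carbonyl]-1,3-oxazolidin-2-one F2. LiOH/H2O2 gives (2R,3R)-5-oxo-2-[4-(triisopropylsilyloxy)phenyl]oxolane-3-carboxylic acid F3, BH3·SMe2 gives (4S,5R)-4-(hydroxymethyl)-5-[4-(triisopropylsilyloxy)phenyl]oxolan-2-one F4, and TBSCl/imidazole gives (4S,5R)-4-[(tert-butyldimethylsilyloxy)methyl]-5-[4-(triisopropylsilyloxy)phenyl]oxolan-2-one F5. The lithium enolate of F5 (LiHMDS, 2.2 equiv, THF, −78 °C) is C-acylated with 4-methoxybenzoyl chloride trans to the C4 substituent to give (3S,4S,5R)-4-[(tert-butyldimethylsilyloxy)methyl]-3-(4-methoxybenzoyl)-5-[4-(triisopropylsilyloxy)phenyl]oxolan-2-one F6. Chelation-controlled reduction with Zn(BH4)2 should give the syn carbinol (3S,4S,5R)-4-[(tert-butyldimethylsilyloxy)methyl]-3-[(S)-hydroxy(4-methoxyphenyl)methyl]-5-[4-(triisopropylsilyloxy)phenyl]oxolan-2-one F7, and HF·pyridine removes the primary TBS ether to reach 24.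

Step 13. What may go wrong: competing Lewis-acid ionisation at the p-methoxybenzylic acetate (loss or scrambling of the C7′ oxygen) or at the benzylic C2–O bond (ring opening), and capture of the oxocarbenium ion by the neighbouring C7′ acetate. Fallback: a radical deoxygenation without Lewis acid, setting out from 26 and coming back at 27. Hydrazine acetate in DMF should cleave only the acetal acetate to give (3S,4S,5R)-3-[(S)-acetoxy(4-methoxyphenyl)methyl]-4-(acetoxymethyl)-5-[4-(triisopropylsilyloxy)phenyl]oxolan-2-ol F8. N-(Phenylseleno)phthalimide and n-Bu3P convert the lactol into [(2R,3S,4S)-4-[(S)-acetoxy(4-methoxyphenyl)methyl]-5-(phenylselanyl)-2-[4-(triisopropylsilyloxy)phenyl]oxolan-3-yl]methyl acetate F9. n-Bu3SnH/AIBN in toluene at 80 °C then reduces the C–Se bond through the α-alkoxy radical to 27.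

Step 11. What may go wrong: insufficient discrimination between the alkyl TES ether and the aryl TIPS ether, or solvolysis at the anisyl carbinol during desilylation. Fallback: both silyl groups are removed on purpose and the phenol is handled as an acetate, setting out from 23 and coming back at 28. TBAF/AcOH gives (3S,4S,5R)-3-[(S)-hydroxy(4-methoxyphenyl)methyl]-4-(hydroxymethyl)-5-(4-hydroxyphenyl)oxolan-2-one F10. DIBAL-H (4.5 equiv, −78 °C) followed by Ac2O/pyridine/DMAP gives (3S,4S,5R)-3-[(S)-acetoxy(4-methoxyphenyl)methyl]-4-(acetoxymethyl)-5-(4-acetoxyphenyl)oxolan-2-yl acetate F11. Et3SiH/BF3·OEt2 at −78 °C gives [(2R,3S,4R)-4-[(S)-acetoxy(4-methoxyphenyl)methyl]-2-(4-acetoxyphenyl)oxolan-3-yl]methyl acetate F12. Pyrrolidine (1.1 equiv, MeCN, 0 °C) should then aminolyse only the aryl acetate to give 28.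

**Further compounds**
F1 | step 8 | (R)-4-benzyl-3-(4-methoxy-4-oxobutanoyl)-1,3-oxazolidin-2-one | COC(=O)CCC(=O)N1[C@H](Cc2ccccc2)COC1=O
F2 | step 8 | (R)-4-benzyl-3-[(2R,3R)-5-oxo-2-[4-(triisopropylsilyloxy)phenyl]oxolane-3-carbonyl]-1,3-oxazolidin-2-one | C1C(=O)O[C@@H](c2ccc(O[Si](C(C)C)(C(C)C)C(C)C)cc2)[C@@H]1C(=O)N1[C@H](Cc2ccccc2)COC1=O
F3 | step 8 | (2R,3R)-5-oxo-2-[4-(triisopropylsilyloxy)phenyl]oxolane-3-carboxylic acid | C1C(=O)O[C@@H](c2ccc(O[Si](C(C)C)(C(C)C)C(C)C)cc2)[C@@H]1C(=O)O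
F4 | step 8 | (4S,5R)-4-(hydroxymethyl)-5-[4-(triisopropylsilyloxy)phenyl]oxolan-2-one | C1C(=O)O[C@@H](c2ccc(O[Si](C(C)C)(C(C)C)C(C)C)cc2)[C@@H]1CO
F5 | step 8 | (4S,5R)-4-[(tert-butyldimethylsilyloxy)methyl]-5-[4-(triisopropylsilyloxy)phenyl]oxolan-2-one | C1C(=O)O[C@@H](c2ccc(O[Si](C(C)C)(C(C)C)C(C)C)cc2)[C@@H]1CO[Si](C)(C)C(C)(C)C
F6 | step 8 | (3S,4S,5R)-4-[(tert-butyldimethylsilyloxy)methyl]-3-(4-methoxybenzoyl)-5-[4-(triisopropylsilyloxy)phenyl]oxolan-2-one | COc1ccc(C(=O)[C@H]2C(=O)O[C@@H](c3ccc(O[Si](C(C)C)(C(C)C)C(C)C)cc3)[C@@H]2CO[Si](C)(C)C(C)(C)C)cc1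
F7 | step 8 | (3S,4S,5R)-4-[(tert-butyldimethylsilyloxy)methyl]-3-[(S)-hydroxy(4-methoxyphenyl)methyl]-5-[4-(triisopropylsilyloxy)phenyl]oxolan-2-one | COc1ccc([C@@H](O)[C@H]2C(=O)O[C@@H](c3ccc(O[Si](C(C)C)(C(C)C)C(C)C)cc3)[C@@H]2CO[Si](C)(C)C(C)(C)C)cc1
F8 | step 13 | (3S,4S,5R)-3-[(S)-acetoxy(4-methoxyphenyl)methyl]-4-(acetoxymethyl)-5-[4-(triisopropylsilyloxy)phenyl]oxolan-2-ol, both C2 epimers | COc1ccc([C@@H](OC(C)=O)[C@H]2C(O)O[C@@H](c3ccc(O[Si](C(C)C)(C(C)C)C(C)C)cc3)[C@@H]2COC(C)=O)cc1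
F9 | step 13 | [(2R,3S,4S)-4-[(S)-acetoxy(4-methoxyphenyl)methyl]-5-(phenylselanyl)-2-[4-(triisopropylsilyloxy)phenyl]oxolan-3-yl]methyl acetate, both C5 epimers | COc1ccc([C@@H](OC(C)=O)[C@H]2C([Se]c3ccccc3)O[C@@H](c3ccc(O[Si](C(C)C)(C(C)C)C(C)C)cc3)[C@@H]2COC(C)=O)cc1
F10 | step 11 | (3S,4S,5R)-3-[(S)-hydroxy(4-methoxyphenyl)methyl]-4-(hydroxymethyl)-5-(4-hydroxyphenyl)oxolan-2-one | COc1ccc([C@@H](O)[C@H]2C(=O)O[C@@H](c3ccc(O)cc3)[C@@H]2CO)cc1
F11 | step 11 | (3S,4S,5R)-3-[(S)-acetoxy(4-methoxyphenyl)methyl]-4-(acetoxymethyl)-5-(4-acetoxyphenyl)oxolan-2-yl acetate, both C2 epimers | COc1ccc([C@@H](OC(C)=O)[C@H]2C(OC(C)=O)O[C@@H](c3ccc(OC(C)=O)cc3)[C@@H]2COC(C)=O)cc1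
F12 | step 11 | [(2R,3S,4R)-4-[(S)-acetoxy(4-methoxyphenyl)methyl]-2-(4-acetoxyphenyl)oxolan-3-yl]methyl acetate | COc1ccc([C@@H](OC(C)=O)[C@H]2CO[C@@H](c3ccc(OC(C)=O)cc3)[C@@H]2COC(C)=O)cc1
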